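**Retrosynthetic overview**
- The strategy rests on the ene-1,4-dione of ring B, C6'(=O)–C1'(coumarin-3-yl)=C2'H–C3'(=O). It is read as a C6' acyl anion added to the β-carbon C1' of a coumarin-3-yl ynone. Cutting C6'–C1' turns the O-TES target into an acyclic isomer, an aldehyde ynone.
- The ynone is cut at C1'–C3(coumarin) by a Sonogashira coupling with 3-bromo-7-methoxycoumarin. It is cut at C2'–C3' by an ethynyl Grignard addition to an α-silyloxy aldehyde. No strong base therefore meets the lactone.
- C6' travels as a 1,3-dithiane, joined at C5'–C6' by opening a 2,2-disubstituted epoxide at its CH2. C4' is set by Sharpless epoxidation of 2-prenylallyl alcohol.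
- Ring order: both coumarin rings are bought. Ring B is the only ring built, in the last C–C bond-forming step, and desilylation ends the route.

Key step: step 12

Remark: locants C1'–C6' refer to ring B (C1' bears the coumarin, C4' is the carbinol). The two carbinol epimers formed at C3' in step 7 are carried together, because step 10 erases that centre.

**Step 1**
Reactants: 1 ethyl 2-(bromomethyl)acrylate; 2 2-methyl-1-propenylmagnesium bromide
Product: 3 ethyl 5-methyl-2-methylidenehex-4-enoate
Conditions: CuI (10 mol %), THF, −78 → −30 °C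
Reagents that add atoms: none
Why: Copper-catalysed allylic substitution of the bromomethyl acrylate by the alkenyl Grignard reagent (SN2 and SN2' attack give the same product) is much faster than conjugate addition to the acrylate formed, and no stereocentre arises.

**Step 2**
Reactants: 3 ethyl 5-methyl-2-methylidenehex-4-enoate
Product: 4 5-methyl-2-methylidenehex-4-en-1-ol (2-prenylallyl alcohol)
Conditions: i-Bu2AlH (2.3 equiv), CH2Cl2, −78 → 0 °C; aq potassium sodium tartrate
Reagents that add atoms: none
Why: Hydride 1,2-reduction of the conjugated ester with i-Bu2AlH stops at the allylic alcohol and leaves both alkenes untouched.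

**Step 3**
Reactants: 4 5-methyl-2-methylidenehex-4-en-1-ol
Product: 5 (S)-[2-(3-methylbut-2-en-1-yl)oxiran-2-yl]methanol
Conditions: Ti(OiPr)4 (10 mol %), L-(+)-diisopropyl tartrate (12 mol %), t-BuOOH (decane), 4 Å MS, CH2Cl2, −20 °C
Reagents that add atoms: tert-butyl hydroperoxide, CC(C)(C)OO
Why: Sharpless asymmetric epoxidation acts only on the titanium-bound allylic alkene (the prenyl alkene is bishomoallylic), and the L-(+)-tartrate delivers oxygen to the face that gives the (S)-epoxide, the same sense as allyl alcohol to (S)-glycidol, which fixes C4'.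

**Step 4**
Reactants: 5 (S)-[2-(3-methylbut-2-en-1-yl)oxiran-2-yl]methanol; 6 1,3-dithiane
Product: 8 (2R)-2-[(1,3-dithian-2-yl)methyl]-5-methylhex-4-ene-1,2-diol, via 2-lithio-1,3-dithiane 7 (not isolated)
Conditions: 6 (3 equiv), n-BuLi (3 equiv), THF, −30 °C; then 5, −30 → 0 °C; H2O
Reagents that add atoms: none
Why: In this Corey–Seebach umpolung the dithiane anion opens the epoxide by SN2 at the unsubstituted CH2, so the C4'–O bond is untouched (the descriptor becomes R only through the priority rules), and the Payne rearrangement of the alkoxide is degenerate here and cannot erode the enantiomeric purity.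

**Step 5**
Reactants: 8 (2R)-2-[(1,3-dithian-2-yl)methyl]-5-methylhex-4-ene-1,2-diol
Product: 9 (2R)-2-[(1,3-dithian-2-yl)methyl]-2-hydroxy-5-methylhex-4-enal
Conditions: SO3·pyridine, DMSO, Et3N, CH2Cl2, 0 °C
Reagents that add atoms: none
Why: Parikh–Doering oxidation converts only the primary alcohol and tolerates thioacetal and alkene, and the aldehyde formed has no α-hydrogen, so C4' cannot epimerise.

**Step 6**
Reactants: 9 (2R)-2-[(1,3-dithian-2-yl)methyl]-2-hydroxy-5-methylhex-4-enal
Product: 10 (2R)-2-[(1,3-dithian-2-yl)methyl]-5-methyl-2-(triethylsilyloxy)hex-4-enal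
Conditions: TESOTf, 2,6-lutidine, CH2Cl2, −78 → 0 °C
Reagents that add atoms: triethylsilyl trifluoromethanesulfonate, CC[Si](CC)(CC)OS(=O)(=O)C(F)(F)F
Why: Silyl triflate with a hindered pyridine base is reactive enough to silylate a tertiary alcohol, and the non-enolisable aldehyde cannot give a silyl enol ether.

**Step 7**
Reactants: 10 (2R)-2-[(1,3-dithian-2-yl)methyl]-5-methyl-2-(triethylsilyloxy)hex-4-enal; 11 ethynylmagnesium bromide
Product: 12 (3RS,4R)-4-[(1,3-dithian-2-yl)methyl]-7-methyl-4-(triethylsilyloxy)oct-6-en-1-yn-3-ol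
Conditions: THF, −78 → 0 °C; H2O
Reagents that add atoms: none
Why: Grignard 1,2-addition of the small acetylide reaches the hindered aldehyde, the cold magnesium alkoxide should not trigger silyl migration, and the new C3' centre needs no control because step 10 removes it.

**Step 8**
Reactants: 13 7-methoxycoumarin
Product: 14 3-bromo-7-methoxycoumarin
Conditions: Br2, NaOAc, AcOH, rt
Reagents that add atoms: bromine, BrBr
Why: Bromine adds across the C3–C4 double bond and acetate removes HBr (addition–elimination), which leaves bromine on C3, the α-carbon of the lactone.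

**Step 9**
Reactants: 12 (3RS,4R)-4-[(1,3-dithian-2-yl)methyl]-7-methyl-4-(triethylsilyloxy)oct-6-en-1-yn-3-ol; 14 3-bromo-7-methoxycoumarin
Product: 15 3-{(3RS,4R)-4-[(1,3-dithian-2-yl)methyl]-3-hydroxy-7-methyl-4-(triethylsilyloxy)oct-6-en-1-yn-1-yl}-7-methoxychromen-2-one
Conditions: PdCl2(PPh3)2 (5 mol %), CuI (10 mol %), Et3N, THF (degassed), rt → 40 °C
Reagents that add atoms: none
Why: In this Sonogashira coupling the α-bromoenoate-type C3–Br bond adds readily to zerovalent palladium, and the only base is an amine, so lactone, silyl ether and dithiane should persist.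

**Step 10**
Reactants: 15 3-{(3RS,4R)-4-[(1,3-dithian-2-yl)methyl]-3-hydroxy-7-methyl-4-(triethylsilyloxy)oct-6-en-1-yn-1-yl}-7-methoxychromen-2-one
Product: 16 3-{(4R)-4-[(1,3-dithian-2-yl)methyl]-7-methyl-3-oxo-4-(triethylsilyloxy)oct-6-en-1-yn-1-yl}-7-methoxychromen-2-one
Conditions: Dess–Martin periodinane (1.2 equiv), dry CH2Cl2, 0 °C
Reagents that add atoms: none
Why: Dess–Martin oxidation of the propargylic alcohol is faster than attack on sulfur in a dry medium with a small excess of oxidant, and it merges the C3' epimers into one ynone.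

**Step 11**
Reactants: 16 3-{(4R)-4-[(1,3-dithian-2-yl)methyl]-7-methyl-3-oxo-4-(triethylsilyloxy)oct-6-en-1-yn-1-yl}-7-methoxychromen-2-one
Product: 17 (3R)-6-(7-methoxy-2-oxo-2H-chromen-3-yl)-3-(3-methylbut-2-en-1-yl)-4-oxo-3-(triethylsilyloxy)hex-5-ynal
Conditions: PhI(OCOCF3)2 (1.5 equiv), MeCN–H2O 9:1, 0 °C, short contact; aq NaHCO3
Reagents that add atoms: water, O
Why: Oxidative thioacetal hydrolysis with the trivalent iodine reagent activates sulfur, water captures the thionium ion, and sulfur leaves as the cyclic disulfide and not as a free thiol, so no thia-Michael addition to the ynone is expected, while the short cold contact spares the prenyl alkene and the tertiary TES ether.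

**Step 12**
Reactants: 17 (3R)-6-(7-methoxy-2-oxo-2H-chromen-3-yl)-3-(3-methylbut-2-en-1-yl)-4-oxo-3-(triethylsilyloxy)hex-5-ynal
Product: 19 3-[(4R)-4-(3-methylbut-2-en-1-yl)-3,6-dioxo-4-(triethylsilyloxy)cyclohex-1-en-1-yl]-7-methoxychromen-2-one, via Breslow enaminol 18 (not isolated)
Conditions: 2-(pentafluorophenyl)-6,7-dihydro-5H-pyrrolo[2,1-c][1,2,4]triazol-2-ium tetrafluoroborate (20 mol %), i-Pr2NEt (20 mol %), degassed toluene (0.02 M), Ar, rt
Reagents that add atoms: none
Why: Proposed new method: the triazolylidene adds to the C6' aldehyde and a proton shift gives the Breslow enaminol 18, whose C6' attacks the ynone β-carbon C1'; the developing in-plane carbanion at C2' (a bent allenolate that the ring cannot make linear) is protonated on its outward lobe by i-Pr2NEtH+, and collapse of the C6' alkoxide expels the carbene and leaves the ketone. The closest known reaction types are the intramolecular Stetter reaction of aldehyde-tethered enones, the carbene-catalysed hydroacylation of tethered alkynes and the 6-endo-dig oxa-Michael closure of 2-hydroxyaryl ynones to flavones; an acyl anion closing on an ynone in this mode has not been shown. Ring B closes 6-endo-dig, helped by the quaternary C4' that folds the chain, and the six-membered ring admits only the cis ene-dione. No stereocentre is created, and C4' is quaternary and takes no part, so its configuration is carried through. The step needs attack at C1' and not at C2': the ketone polarises the alkyne so that only C1' attack places charge next to C3'=O, 5-exo-dig attack would leave an unstabilised vinyl anion at C1', and a crossed benzoin at C3' would need a four-membered ring. It also needs the C4' oxygen to stay: the TES ether blocks retro-aldol cleavage, and a weakly basic, electron-poor carbene with only catalytic amine at room temperature keeps E1cB loss of silanol and enolate closure from C5' slow.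

**Step 13**
Reactants: 19 3-[(4R)-4-(3-methylbut-2-en-1-yl)-3,6-dioxo-4-(triethylsilyloxy)cyclohex-1-en-1-yl]-7-methoxychromen-2-one
Product: 20 3-[(4R)-4-hydroxy-4-(3-methylbut-2-en-1-yl)-3,6-dioxocyclohex-1-en-1-yl]-7-methoxy-2H-chromen-2-one (target)
Conditions: HF·pyridine, excess pyridine, THF, 0 °C → rt; pH 7 phosphate buffer
Reagents that add atoms: none
Why: Fluoride-driven Si–O cleavage in a pyridine-buffered, weakly acidic medium forms neither the C5' enolate needed for dehydration to the quinone nor the alkoxide needed for retro-aldol cleavage, and the C4'–O bond is not broken, so the configuration is kept.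

**Compound list**
1 | ethyl 2-(bromomethyl)acrylate | CCOC(=O)C(=C)CBr | starting material
2 | 2-methyl-1-propenylmagnesium bromide | CC(C)=C[Mg]Br | starting material
3 | ethyl 5-methyl-2-methylidenehex-4-enoate | CCOC(=O)C(=C)CC=C(C)C | intermediate
4 | 5-methyl-2-methylidenehex-4-en-1-ol | OCC(=C)CC=C(C)C | intermediate
5 | (S)-[2-(3-methylbut-2-en-1-yl)oxiran-2-yl]methanol | OC[C@@]1(CC=C(C)C)CO1 | intermediate
6 | 1,3-dithiane | C1CSCSC1 | starting material
7 | 2-lithio-1,3-dithiane (not isolated) | [Li]C1SCCCS1 | intermediate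
8 | (2R)-2-[(1,3-dithian-2-yl)methyl]-5-methylhex-4-ene-1,2-diol | OC[C@@](O)(CC=C(C)C)CC1SCCCS1 | intermediate
9 | (2R)-2-[(1,3-dithian-2-yl)methyl]-2-hydroxy-5-methylhex-4-enal | O=C[C@@](O)(CC=C(C)C)CC1SCCCS1 | intermediate
10 | (2R)-2-[(1,3-dithian-2-yl)methyl]-5-methyl-2-(triethylsilyloxy)hex-4-enal | O=C[C@@](O[Si](CC)(CC)CC)(CC=C(C)C)CC1SCCCS1 | intermediate
11 | ethynylmagnesium bromide | C#C[Mg]Br | starting material
12 | (3RS,4R)-4-[(1,3-dithian-2-yl)methyl]-7-methyl-4-(triethylsilyloxy)oct-6-en-1-yn-3-ol | C#CC(O)[C@@](O[Si](CC)(CC)CC)(CC=C(C)C)CC1SCCCS1 | intermediate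
13 | 7-methoxycoumarin | COc1ccc2ccc(=O)oc2c1 | starting material
14 | 3-bromo-7-methoxycoumarin | COc1ccc2cc(Br)c(=O)oc2c1 | intermediate
15 | 3-{(3RS,4R)-4-[(1,3-dithian-2-yl)methyl]-3-hydroxy-7-methyl-4-(triethylsilyloxy)oct-6-en-1-yn-1-yl}-7-methoxychromen-2-one | COc1ccc2cc(C#CC(O)[C@@](O[Si](CC)(CC)CC)(CC=C(C)C)CC3SCCCS3)c(=O)oc2c1 | intermediate
16 | 3-{(4R)-4-[(1,3-dithian-2-yl)methyl]-7-methyl-3-oxo-4-(triethylsilyloxy)oct-6-en-1-yn-1-yl}-7-methoxychromen-2-one | COc1ccc2cc(C#CC(=O)[C@@](O[Si](CC)(CC)CC)(CC=C(C)C)CC3SCCCS3)c(=O)oc2c1 | intermediate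
17 | (3R)-6-(7-methoxy-2-oxo-2H-chromen-3-yl)-3-(3-methylbut-2-en-1-yl)-4-oxo-3-(triethylsilyloxy)hex-5-ynal | O=CC[C@](O[Si](CC)(CC)CC)(CC=C(C)C)C(=O)C#Cc1cc2ccc(OC)cc2oc1=O | intermediate
18 | Breslow enaminol of 17 and the triazolylidene (not isolated) | OC(C[C@](O[Si](CC)(CC)CC)(CC=C(C)C)C(=O)C#Cc1cc2ccc(OC)cc2oc1=O)=C1N(c2c(F)c(F)c(F)c(F)c2F)N=C2CCCN12 | intermediate
19 | 3-[(4R)-4-(3-methylbut-2-en-1-yl)-3,6-dioxo-4-(triethylsilyloxy)cyclohex-1-en-1-yl]-7-methoxychromen-2-one | COc1ccc2cc(C3=CC(=O)[C@@](O[Si](CC)(CC)CC)(CC=C(C)C)CC3=O)c(=O)oc2c1 | intermediate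
20 | 3-[(4R)-4-hydroxy-4-(3-methylbut-2-en-1-yl)-3,6-dioxocyclohex-1-en-1-yl]-7-methoxy-2H-chromen-2-one | COc1ccc2cc(C3=CC(=O)[C@@](O)(CC=C(C)C)CC3=O)c(=O)oc2c1 | target

**Step count**
- Total steps: 13.
- Longest linear sequence: 12 (steps 1–7 and 9–13). Step 8 is the side branch.

**Steps most likely to fail**

1. **Step 12.**
   - The carbene may be tied up by conjugate addition to the ynone or to coumarin C4.
   - The amine may induce loss of silanol from the β-silyloxy aldehyde or enolate closure from C5'.
   - The 6-endo closure may be too slow because the forming vinyl anion is bent.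
   - Fallback (known chemistry), setting out from 17 and returning at 19. Anti hydroiodination of the ynone with NaI in AcOH at rt puts iodine on C1', cis to the C3' carbonyl, and gives the (Z)-β-iodoenone aldehyde F1. Nozaki–Hiyama–Kishi closure (CrCl2 in excess, catalytic NiCl2, DMF, rt) forms C6'–C1' and gives the ring carbinol F2 as C6' epimers. Dess–Martin oxidation of that allylic alcohol gives 19.

2. **Step 11.**
   - Sulfur fragments released during unmasking may add to the ynone.
   - The oxidant may attack the prenyl alkene.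
   - The acid formed may start desilylation.
   - Fallback, setting out from 15 and returning at 17. The dithiane is hydrolysed before any ynone exists (MeI, CaCO3, MeCN–H2O, 40 °C), and the freed aldehyde is trapped by the C3' hydroxyl as the five-membered lactol F3. NaBH4 in EtOH at 0 °C reduces the open form to the 1,4-diol F4. A double Swern oxidation ((COCl)2, DMSO, CH2Cl2, −78 °C, then Et3N) activates both alcohols before base is added, so lactone formation is excluded, and gives 17 directly.

3. **Step 13.**
   - The hindered tertiary silyl ether may cleave slowly.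
   - Prolonged exposure may cause dehydration to the quinone or retro-aldol opening.
   - Fallback, setting out from 19 and returning at 20, as a redox detour that removes the acidifying ketones before deprotection. Luche reduction (NaBH4, CeCl3·7H2O, MeOH, −78 °C) of both ring ketones gives the silylated ene-diol F5. n-Bu4NF in THF then frees the triol F6 without any enolisable carbonyl in ring B. Neutral oxidation of the two allylic secondary alcohols with MnO2 in CH2Cl2 gives 20, with the tertiary carbinol untouched.

**Further compounds**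
F1 | step 12 | (3R,5Z)-6-iodo-6-(7-methoxy-2-oxo-2H-chromen-3-yl)-3-(3-methylbut-2-en-1-yl)-4-oxo-3-(triethylsilyloxy)hex-5-enal | O=CC[C@](O[Si](CC)(CC)CC)(CC=C(C)C)C(=O)/C=C(\I)c1cc2ccc(OC)cc2oc1=O
F2 | step 12 | 3-[(4R)-6-hydroxy-4-(3-methylbut-2-en-1-yl)-3-oxo-4-(triethylsilyloxy)cyclohex-1-en-1-yl]-7-methoxychromen-2-one (C6' epimers) | COc1ccc2cc(C3=CC(=O)[C@@](O[Si](CC)(CC)CC)(CC=C(C)C)CC3O)c(=O)oc2c1
F3 | step 11 | 3-{[(3R)-5-hydroxy-3-(3-methylbut-2-en-1-yl)-3-(triethylsilyloxy)oxolan-2-yl]ethynyl}-7-methoxychromen-2-one (epimers at oxolane C2 and C5) | COc1ccc2cc(C#CC3OC(O)C[C@]3(O[Si](CC)(CC)CC)CC=C(C)C)c(=O)oc2c1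
F4 | step 11 | 3-[(3RS,4R)-3-hydroxy-4-(2-hydroxyethyl)-7-methyl-4-(triethylsilyloxy)oct-6-en-1-yn-1-yl]-7-methoxychromen-2-one | COc1ccc2cc(C#CC(O)[C@@](O[Si](CC)(CC)CC)(CC=C(C)C)CCO)c(=O)oc2c1
F5 | step 13 | 3-[(4R)-3,6-dihydroxy-4-(3-methylbut-2-en-1-yl)-4-(triethylsilyloxy)cyclohex-1-en-1-yl]-7-methoxychromen-2-one (carbinol epimers) | COc1ccc2cc(C3=CC(O)[C@@](O[Si](CC)(CC)CC)(CC=C(C)C)CC3O)c(=O)oc2c1
F6 | step 13 | 3-[(4R)-3,4,6-trihydroxy-4-(3-methylbut-2-en-1-yl)cyclohex-1-en-1-yl]-7-methoxychromen-2-one (carbinol epimers) | COc1ccc2cc(C3=CC(O)[C@@](O)(CC=C(C)C)CC3O)c(=O)oc2c1
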